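Heat both fills and drains these flasks.

| setting | Monday's | Saturday's | Friday's | Sunday's |
|---|---|---|---|---|
| solid monomer | 3.0 M | 3.0 M | 3.0 M | 3.0 M |
| initiator | 2 mol% | 2 mol% | 2 mol% | 2 mol% |
| temperature | 20 °C | 5 °C |  | 35 °C |
| time | 40 h | 40 h | 40 h | 40 h |
| remark |  |  | at 5 °C until 12 h, from then on at 35 °C |  |

- which flask leads in amount of monomer in chains, in percent of the solid monomer charged ("all alike" within 1.5 percentage points) (Monday's / Saturday's / Friday's / Sunday's / all alike)
- how much monomer in chains is there at the end, in percent of the solid monomer charged: Monday's
- how much monomer in chains is there at the end, in percent of the solid monomer charged: Saturday's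
- how much monomer in chains is there at the end, in percent of the solid monomer charged: Friday's
- how much monomer in chains is there at the end, in percent of the solid monomer charged: Sunday's

- what is said of monomer in chains includes crystals
- where a step has two of a species, its rate is k times that concentration squared, and two are used at each turn
- solid monomer, crystals is a solid; its amount is given per volume of the solution
- the constants hold at 35 °C; other temperatures follow from the activation energies
- at the start none of the solid monomer is in solution

    initiator → 2 initiating radical (k1 = 0.00528 h⁻¹, Ea1 = 108 kJ mol⁻¹)
    monomer in chains → over-reaction product (k2 = 0.151 h⁻¹, Ea2 = 100 kJ mol⁻¹)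
    free monomer + initiating radical → growing radical + monomer in chains (k3 = 1.22 × 10⁷ M⁻¹ h⁻¹, Ea3 = 37.0 kJ mol⁻¹)
    crystals ⇌ monomer in chains, rate k4*(cs4 - [monomer in chains]) while solid is left; crystals form when [monomer in chains] > cs4 (cs4 = 0.24 M, k4 = 5.10 h⁻¹)
    free monomer + growing radical → monomer in chains + growing radical, rate k5*[growing radical]*[free monomer] (k5 = 2.34 × 10⁶ M⁻¹ h⁻¹, Ea5 = 36.0 kJ mol⁻¹)
    solid monomer ⇌ free monomer, rate k6*(cs6 - [free monomer]) while solid is left; crystals form when [free monomer] > cs6 (cs6 = 1.8 M, k6 = 0.518 h⁻¹)
    2 growing radical → dead chain (k7 = 6.9 × 10⁶ M⁻¹ s⁻¹, Ea7 = 16.0 kJ mol⁻¹)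
    (constants at 35 °C)

Solid monomer dissolves into free monomer up to a ceiling of 1.8 M. Growing radical turns free monomer into monomer in chains, which crystallises above 0.24 M, and the dissolved part over-reacts with a constant of 0.151 h⁻¹ at 35 °C. Two times are compared here. While crystals hold the dissolved monomer in chains at its ceiling, over-reaction is a steady leak, so the charge divided by that constant and that ceiling gives 82.8 h. This is the drain time, the hours the leak at 35 °C needs to consume the whole charge.

The other is the fill time. [growing radical] settles where starting balances dying, at the square root of the initiator's breakdown constant times [initiator] over the termination constant, which is 1.13 × 10⁻⁷ M at 35 °C. Free monomer at its ceiling then enters chains at 0.476 M h⁻¹, so at that pace the charge needs about 6.31 h.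

Filling is 13.1 times shorter than draining, so Sunday's should fill early and then leak. Counted over its whole 40 h, the leak costs about 48.3 % of the charge and leaves about 51.7 %.

Cooling from 35 °C to 5 °C slows over-reaction by a factor of 67. Monday's lies midway in temperature, so the root of that factor gives a rough drain time of 679 h, far longer than its run. Monday's leak costs about 5.89 %, so the reckoning allows Monday's about 94.1 % in chains. That allowance stands above Sunday's, but this reckoning stops there, since how far Monday's fills remains open.

The forecast names Monday's, with 76 % there, 18 % for Saturday's, 64 % for Friday's and 51 % for Sunday's. Its ground is that the small cold leak “lets Monday's 20 °C flask beat the hotter flasks that convert fully but lose more”. The reckoned figure for Sunday's stands slightly higher than the forecast's.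

Monday's leads with 75.9 %, ahead of Friday's 64.5 %, Sunday's 51.7 % and Saturday's 18.3 %.

After 40.0 h, Monday's still holds 17.8 % as free monomer and 6.38 % as over-reaction product. A neighbour flask runs Monday's recipe on 0.75 M of solid monomer, a quarter of the charge under the same ceiling, so its drain time shrinks to 170 h and 40 h cost 23.5 %. That neighbour ends with 20.6 % over-reaction product and 43.0 % monomer in chains, less than Sunday's 51.7 %.

The rate constants were chosen freely.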